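**Retrosynthetic overview**

1. The strategy rests on one feature of the six-membered carbocycle: C1 (tertiary carbinol bearing C7H2OBz) lies between C2 and C6 and para to C4. In 4-hydroxy-4-(benzoyloxymethyl)cyclohexa-2,5-dienone C1 is therefore a prochiral centre flanked by two enantiotopic enone arms (C2=C3 and C6=C5) that share the C4 carbonyl.
2. Key disconnection: the C6–O bond, formed by catalyst-controlled intramolecular oxa-Michael addition of the phenylboronic hemiester on O1. This closes the only ring made in the route, a cis-fused 1,3,2-dioxaborolane (the carbocycle is bought as the quinone monoketal), and sets C1 and C6.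
3. The para-quinol comes from 4,4-dimethoxycyclohexadienone by Tamao hydroxymethylation, O7 benzoylation and ketal hydrolysis.
4. The remaining C4 enone carries the rest: boronate exchanged for acetonide, C5–O by Rubottom oxidation, C2–O and the C3=C4 alkene by epoxidation and Wharton transposition.
5. Endgame: C2 benzoate, desilylation at C5, Mitsunobu inversion with benzoic acid (C5–OBz cis to O6), acetonide hydrolysis.

Key step: step 5

Conventions: target numbering (C1–C7) is used for every ring compound; α is the face of O1 and O6, β is the face of C7. Names given in enone numbering are marked as such.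
Catalyst: the amine–thiourea pseudo-enantiomer used is the one selecting the enone arm that leads to the (1S,6S) boronate. The sense of induction on a para-quinol cannot be derived beforehand and is to be established on the first run.

**Route**

Step 1
Reactants: 1 4,4-dimethoxycyclohexa-2,5-dien-1-one; 2 (chloromethyl)(isopropoxy)dimethylsilane
Product: 4 1-{[isopropoxy(dimethyl)silyl]methyl}-4,4-dimethoxycyclohexa-2,5-dien-1-ol, via Grignard reagent 3 (not isolated)
Conditions: 2, Mg, BrCH2CH2Br (cat.), THF, rt to reflux; then 1, THF, −78 to 0 °C; aq. NH4Cl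
Reagents that add atoms: none
Why: Grignard 1,2-addition of the Tamao hydroxymethyl-anion equivalent to the only free carbonyl of the quinone monoketal, the ketal masking the second carbonyl and the alkoxysilane resisting Peterson elimination at the magnesium alkoxide stage.

Step 2
Reactants: 4 1-{[isopropoxy(dimethyl)silyl]methyl}-4,4-dimethoxycyclohexa-2,5-dien-1-ol
Product: 5 1-(hydroxymethyl)-4,4-dimethoxycyclohexa-2,5-dien-1-ol
Conditions: 30% H2O2, KF, KHCO3, MeOH/THF (1:1), rt; aq. Na2S2O3
Reagents that add atoms: hydrogen peroxide, OO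
Why: Tamao–Fleming oxidation turns the fluoride-activated C7–Si bond into C7–OH under bicarbonate buffering, which should neither ionise the bis-allylic tertiary alcohol nor hydrolyse the ketal.

Step 3
Reactants: 5 1-(hydroxymethyl)-4,4-dimethoxycyclohexa-2,5-dien-1-ol; 6 benzoyl chloride
Product: 7 (1-hydroxy-4,4-dimethoxycyclohexa-2,5-dien-1-yl)methyl benzoate
Conditions: BzCl (1.05 equiv), pyridine, CH2Cl2, −10 to 0 °C
Reagents that add atoms: none
Why: Pyridine-mediated acylation distinguishes the unhindered primary hydroxyl from the tertiary one, and the basic medium preserves the acid-labile ketal.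

Step 4
Reactants: 7 (1-hydroxy-4,4-dimethoxycyclohexa-2,5-dien-1-yl)methyl benzoate
Product: 8 4-(benzoyloxymethyl)-4-hydroxycyclohexa-2,5-dien-1-one (para-quinol)
Conditions: PPTS (10 mol%), acetone/H2O (10:1), rt
Reagents that add atoms: water, O
Why: Mild acid hydrolysis of the dimethyl ketal releases the cross-conjugated dienone, while the benzoate and tertiary hydroxyl are unaffected and the quaternary C1 prevents aromatisation.

Step 5
Reactants: 8 4-(benzoyloxymethyl)-4-hydroxycyclohexa-2,5-dien-1-one; 9 phenylboronic acid
Product: 11 cis-fused phenylboronate of (4S,5S)-4-(benzoyloxymethyl)-4,5-dihydroxycyclohex-2-en-1-one (enone numbering), via boronic acid hemiester 10 (not isolated)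
Conditions: PhB(OH)2 (1.5 equiv), the N′-[3,5-bis(trifluoromethyl)phenyl]thiourea of either 9-amino-9-deoxy-epi-quinidine or 9-amino-9-deoxy-epi-quinine (20 mol%, whichever pseudo-enantiomer leads to 11), 4 Å MS, toluene, rt
Reagents that add atoms: none
Why: Proposed new method: the tertiary hydroxyl of 8 condenses reversibly with PhB(OH)2 to hemiester 10 (the sieves take up the water), the quinuclidine nitrogen of the catalyst binds boron and raises the nucleophilicity of the remaining B–OH oxygen while the thiourea hydrogen-bonds the dienone carbonyl, and that oxygen adds intramolecularly to C6, one of the two enantiotopic β-carbons. The closest known reaction type is the amine–thiourea-catalysed oxa-Michael addition of boronic acid hemiesters to acyclic γ-hydroxy enones, and chiral-acid oxa-Michael desymmetrisations of para-quinols show that an oxygen nucleophile tethered to O1 can tell the two arms of such a dienone apart; their use together on a tertiary quinol is the untested part. The 1,3,2-dioxaborolane closes by 5-exo-trig attack of oxygen on the C6 terminus of the C6=C5 enone arm, and a five-membered ring fused to the cyclohexenone can only be cis, so O6 arrives on the face that O1 occupies. C1 becomes stereogenic because the two arms are no longer equivalent, and its configuration and that of C6 are both decided by which arm the chiral catalyst presents to the boronate oxygen, since the substrate has no bias of its own. The step needs enantiotopic-group selectivity and mono-addition: the one hydroxyl can deliver only one oxygen, and the cyclic boronate should hold the β-oxygen against retro-Michael loss.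

Step 6
Reactants: 11 cis-fused phenylboronate of (4S,5S)-4-(benzoyloxymethyl)-4,5-dihydroxycyclohex-2-en-1-one
Product: 12 (4S,5S)-4-(benzoyloxymethyl)-4,5-(isopropylidenedioxy)cyclohex-2-en-1-one (acetonide enone; enone numbering)
Conditions: pinacol (1.5 equiv), 2,2-dimethoxypropane, PPTS (10 mol%), acetone, rt
Reagents that add atoms: 2,2-dimethoxypropane, COC(C)(C)OC
Why: Acid-catalysed boronic ester transesterification hands the phenylboron unit to pinacol while the cis-diol is captured as its isopropylidene ketal (transketalisation), so the elimination-prone free β-hydroxy ketone should not accumulate and neither stereocentre is touched.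

Step 7
Reactants: 12 (4S,5S)-4-(benzoyloxymethyl)-4,5-(isopropylidenedioxy)cyclohex-2-en-1-one
Product: 13 TBS dienol ether of 12 (silyloxy diene C2=C3–C4(OTBS)=C5; 1S,6S)
Conditions: TBSOTf (1.3 equiv), Et3N (2.5 equiv), CH2Cl2, −78 to 0 °C
Reagents that add atoms: tert-butyldimethylsilyl trifluoromethanesulfonate, CC(C)(C)[Si](C)(C)OS(=O)(=O)C(F)(F)F
Why: Soft enolisation with silyl triflate and amine: C5 holds the only enolisable hydrogens because the γ-position C1 is quaternary, so the cross-conjugated 2-silyloxy diene should form without a free enolate that could expel O6 by E1cB elimination.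

Step 8
Reactants: 13 TBS dienol ether of 12
Product: 15 (4S,5S,6S)-4-(benzoyloxymethyl)-6-(tert-butyldimethylsilyloxy)-4,5-(isopropylidenedioxy)cyclohex-2-en-1-one (enone numbering; 5β-silyloxy enone in target numbering), via silyloxy epoxide 14 (not isolated)
Conditions: mCPBA (1.1 equiv), NaHCO3, CH2Cl2, −20 °C to rt
Reagents that add atoms: 3-chloroperoxybenzoic acid, OOC(=O)c1cccc(Cl)c1
Why: Rubottom oxidation: the peracid should epoxidise the electron-rich C4=C5 enol ether on the β face, opposite the dioxolane attached at C6, and the silyloxy oxirane opens with 1,4-silyl migration to the α′-silyloxy ketone, which sets C5–O β (trans to O6).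

Step 9
Reactants: 15 5β-silyloxy enone
Product: 16 2β,3β-epoxy-4-ketone (2,3-epoxide of 15 on the β face)
Conditions: t-BuOOH (2 equiv, in decane), DBU (1.1 equiv), CH2Cl2, 0 °C
Reagents that add atoms: tert-butyl hydroperoxide, CC(C)(C)OO
Why: Weitz–Scheffer nucleophilic epoxidation: the peroxide anion should add to C2 anti to the allylic C1–O bond and the dioxolane ring, and the enolate then closes the oxirane, which sets C2 and C3 together on the β face.

Step 10
Reactants: 16 2β,3β-epoxy-4-ketone
Product: 18 allylic alcohol (2β-OH; C3=C4; 5β-OTBS; 1,6-acetonide; 7-benzoate), via epoxy hydrazone 17 (not isolated)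
Conditions: N2H4·H2O (3 equiv), AcOH (0.5 equiv), MeOH, 0 °C to rt
Reagents that add atoms: none
Why: Wharton transposition: the hydrazone tautomerises with opening of the oxirane to an alkenyl diazene that loses N2, which moves the unsaturation to C3=C4 and leaves the unbroken C2–O bond of the epoxide as the β allylic hydroxyl.

Step 11
Reactants: 18 allylic alcohol; 6 benzoyl chloride
Product: 19 2β-benzoate of 18
Conditions: BzCl (2 equiv), pyridine, DMAP (20 mol%), CH2Cl2, 0 °C to rt
Reagents that add atoms: none
Why: DMAP-catalysed acylation of the only free hydroxyl; the C2–O bond is not broken, so the β configuration is kept.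

Step 12
Reactants: 19 2β-benzoate of 18
Product: 20 5β-alcohol (2β,7-dibenzoate; 1,6-acetonide)
Conditions: HF·pyridine, pyridine/THF, 0 °C to rt
Reagents that add atoms: none
Why: Fluoride-mediated cleavage of the silyl ether under buffered, weakly acidic conditions that should not promote benzoyl migration and that leave the acetonide and both esters in place.

Step 13
Reactants: 20 5β-alcohol; 21 benzoic acid
Product: 22 tribenzoate acetonide (2β,5α,7-tribenzoate; O1/O6 isopropylidene)
Conditions: PPh3 (2 equiv), DIAD (2 equiv), PhCO2H (2 equiv), THF, 0 °C to rt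
Reagents that add atoms: none
Why: Mitsunobu reaction: benzoate displaces the alkoxyphosphonium group at the allylic C5 by SN2 with inversion, turning the β alcohol into the α benzoate cis to O6, with every other oxygen protected.

Step 14
Reactants: 22 tribenzoate acetonide
Product: 23 [(1S,2S,5S,6S)-2,5-bis(benzoyloxy)-1,6-dihydroxycyclohex-3-en-1-yl]methyl benzoate (target)
Conditions: TFA/H2O (9:1), CH2Cl2, 0 °C
Reagents that add atoms: none
Why: Acid hydrolysis of the isopropylidene ketal; benzoates should survive cold aqueous trifluoroacetic acid, no C–O bond at a stereocentre is broken, and short exposure limits acyl migration to the freed hydroxyls.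

**Compound list**

1 | 4,4-dimethoxycyclohexa-2,5-dien-1-one | COC1(OC)C=CC(=O)C=C1 | starting material
2 | (chloromethyl)(isopropoxy)dimethylsilane | CC(C)O[Si](C)(C)CCl | starting material
3 | [(isopropoxydimethylsilyl)methyl]magnesium chloride (Grignard reagent, not isolated) | CC(C)O[Si](C)(C)C[Mg]Cl | intermediate
4 | 1-{[isopropoxy(dimethyl)silyl]methyl}-4,4-dimethoxycyclohexa-2,5-dien-1-ol | CC(C)O[Si](C)(C)CC1(O)C=CC(OC)(OC)C=C1 | intermediate
5 | 1-(hydroxymethyl)-4,4-dimethoxycyclohexa-2,5-dien-1-ol | OCC1(O)C=CC(OC)(OC)C=C1 | intermediate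
6 | benzoyl chloride | O=C(Cl)c1ccccc1 | starting material
7 | (1-hydroxy-4,4-dimethoxycyclohexa-2,5-dien-1-yl)methyl benzoate | O=C(OCC1(O)C=CC(OC)(OC)C=C1)c1ccccc1 | intermediate
8 | 4-(benzoyloxymethyl)-4-hydroxycyclohexa-2,5-dien-1-one (para-quinol, key-step precursor) | O=C1C=CC(O)(COC(=O)c2ccccc2)C=C1 | intermediate
9 | phenylboronic acid | OB(O)c1ccccc1 | starting material
10 | phenylboronic acid hemiester on the tertiary oxygen of 8 (not isolated) | O=C1C=CC(COC(=O)c2ccccc2)(OB(O)c2ccccc2)C=C1 | intermediate
11 | cis-fused phenylboronate (2-phenyl-1,3,2-dioxaborolane) of (4S,5S)-4-(benzoyloxymethyl)-4,5-dihydroxycyclohex-2-en-1-one; target C1 and C6 both S, O1 and O6 cis | O=C1C=C[C@@]2(COC(=O)c3ccccc3)OB(c3ccccc3)O[C@H]2C1 | intermediate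
12 | (4S,5S)-4-(benzoyloxymethyl)-4,5-(isopropylidenedioxy)cyclohex-2-en-1-one (cis-fused acetonide enone) | O=C1C=C[C@@]2(COC(=O)c3ccccc3)OC(C)(C)O[C@H]2C1 | intermediate
13 | TBS dienol ether of 12: C2=C3–C4(OTBS)=C5 diene, (1S,6S), 1,6-acetonide, 7-benzoate | CC(C)(C)[Si](C)(C)OC1=C[C@@H]2OC(C)(C)O[C@]2(COC(=O)c2ccccc2)C=C1 | intermediate
14 | 4,5-epoxide of 13 on the β face, OTBS on C4 (silyloxy epoxide, not isolated) | CC(C)(C)[Si](C)(C)O[C@@]1(O2)C=C[C@@]3(COC(=O)c4ccccc4)OC(C)(C)O[C@H]3[C@@H]12 | intermediate
15 | (4S,5S,6S)-4-(benzoyloxymethyl)-6-(tert-butyldimethylsilyloxy)-4,5-(isopropylidenedioxy)cyclohex-2-en-1-one; in target numbering C5–OTBS is β, trans to O6 | O=C1C=C[C@@]2(COC(=O)c3ccccc3)OC(C)(C)O[C@H]2[C@@H]1O[Si](C)(C)C(C)(C)C | intermediate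
16 | 2β,3β-epoxy-4-ketone: epoxide of 15 on the face opposite the acetonide, 5β-OTBS | O=C1[C@@H]2O[C@@H]2[C@@]3(COC(=O)c4ccccc4)OC(C)(C)O[C@H]3[C@@H]1O[Si](C)(C)C(C)(C)C | intermediate
17 | C4 hydrazone of 16 (not isolated) | NN=C1[C@@H]2O[C@@H]2[C@@]3(COC(=O)c4ccccc4)OC(C)(C)O[C@H]3[C@@H]1O[Si](C)(C)C(C)(C)C | intermediate
18 | allylic alcohol: 2β-OH, C3=C4 alkene, 5β-OTBS, O1/O6 acetonide (α), 7-benzoate | O=C(OC[C@@]1(OC(C)(C)O2)[C@@H](O)C=C[C@@H](O[Si](C)(C)C(C)(C)C)[C@@H]12)c1ccccc1 | intermediate
19 | 2β-benzoate of 18 (5β-OTBS, acetonide, 7-benzoate) | O=C(OC[C@@]1(OC(C)(C)O2)[C@@H](OC(=O)c3ccccc3)C=C[C@@H](O[Si](C)(C)C(C)(C)C)[C@@H]12)c1ccccc1 | intermediate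
20 | 5β-alcohol: 2β,7-dibenzoate, O1/O6 acetonide, C3=C4 | O=C(OC[C@@]1(OC(C)(C)O2)[C@@H](OC(=O)c3ccccc3)C=C[C@@H](O)[C@@H]12)c1ccccc1 | intermediate
21 | benzoic acid | O=C(O)c1ccccc1 | starting material
22 | tribenzoate acetonide: 2β-OBz, 5α-OBz (cis to O6), 7-OBz, O1/O6 isopropylidene | O=C(OC[C@@]1(OC(C)(C)O2)[C@@H](OC(=O)c3ccccc3)C=C[C@H](OC(=O)c3ccccc3)[C@@H]12)c1ccccc1 | intermediate
23 | [(1S,2S,5S,6S)-2,5-bis(benzoyloxy)-1,6-dihydroxycyclohex-3-en-1-yl]methyl benzoate | O=C(OC[C@@]1(O)[C@@H](OC(=O)c2ccccc2)C=C[C@H](OC(=O)c2ccccc2)[C@@H]1O)c1ccccc1 | target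

**Step count and risks**

Total steps: 14. Longest linear sequence: 14 steps (1 to 23).

Steps most likely to fail:

1. Step 5 (proposed new method). Hemiester formation at the hindered tertiary hydroxyl may be slow, the catalyst may discriminate the two enone arms poorly, and reversible retro-oxa-Michael opening may erode the enantiomeric purity. The fallback uses known chemistry and sets out from 8. A chiral phosphoric acid such as TRIP (the enantiomer that gives the 1S,6S series), with 3-methylbutanal in CH2Cl2 over 4 Å MS, should effect the established acetalisation/oxa-Michael cascade of para-quinols: the hemiacetal formed on O1 adds to one enone arm to give the cis-fused 2-isobutyl-1,3-dioxolane enone F1. Hydrolysis of the acetal in cold aqueous TFA should give the (4S,5S)-dihydroxy enone F2. Treatment with 2,2-dimethoxypropane and PPTS in acetone converts it into the acetonide, and the route is rejoined at 12.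

2. Step 10. Hydrazinolysis of the benzoate may compete, hydrazone formation at a ketone flanked by two oxygenated carbons may stall, and the base-sensitive β-alkoxy ketone may already suffer epimerisation at C5 or elimination of O6 in step 9. The fallback sets out from 12 and avoids steps 7 to 10. Kinetic enolisation with LiN(SiMe3)2 and trapping with PhNTf2 in THF at −78 °C gives the dienyl triflate F3. Reduction with Pd(OAc)2, PPh3, Bu3N and HCO2H in DMF at 60 °C gives the cyclohexa-1,3-diene acetonide F4. Photooxygenation (O2, tetraphenylporphyrin, visible light, CH2Cl2, −20 °C) should add singlet oxygen across C2 and C5 on the face opposite the dioxolane to give the endoperoxide F5. Thiourea in MeOH reduces the O–O bond to the 2β,5β-diol F6. Silylation of the less hindered C5 hydroxyl (TBSCl, imidazole, DMF, 0 °C; the C2 hydroxyl is shielded by the quaternary C1) returns to the route at 18.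

3. Step 13. Backside approach to C5 is on the face of the dioxolane ring, so SN2′ attack at C3 or elimination may compete with clean inversion. The fallback sets out from 20 and replaces substitution by oxidation and reduction. Dess–Martin periodinane with NaHCO3 in CH2Cl2 gives the C5 ketone, the C3=C4–C5 enone F7. Luche reduction (NaBH4, CeCl3·7H2O, MeOH, −78 °C) should deliver hydride from the β face, opposite the dioxolane, to give the 5α-alcohol F8 cis to O6. Benzoylation (BzCl, pyridine, DMAP, CH2Cl2) comes back to the route at 22.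

**Further compounds**

F1 | step 5 | cis-fused 2-isobutyl-1,3-dioxolane enone (1S,6S; acetal carbon configuration not defined) | O=C1C=C[C@@]2(COC(=O)c3ccccc3)OC(CC(C)C)O[C@H]2C1
F2 | step 5 | (4S,5S)-4-(benzoyloxymethyl)-4,5-dihydroxycyclohex-2-en-1-one | O=C1C=C[C@@](COC(=O)c2ccccc2)(O)[C@@H](O)C1
F3 | step 10 | dienyl triflate of 12 (C2=C3–C4(OTf)=C5; 1S,6S) | O=S(=O)(OC1=C[C@@H]2OC(C)(C)O[C@]2(COC(=O)c2ccccc2)C=C1)C(F)(F)F
F4 | step 10 | cyclohexa-2,4-diene with O1/O6 acetonide and 7-benzoate (1S,6S) | C1=C[C@@H]2OC(C)(C)O[C@]2(COC(=O)c2ccccc2)C=C1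
F5 | step 10 | 2β,5β-endoperoxide (O–O bridge from C2 to C5, C3=C4, acetonide on the α face) | O=C(OC[C@@]1(OC(C)(C)O2)[C@@H](O3)C=C[C@@H](O3)[C@@H]12)c1ccccc1
F6 | step 10 | 2β,5β-diol with C3=C4, O1/O6 acetonide and 7-benzoate | O=C(OC[C@@]1(OC(C)(C)O2)[C@@H](O)C=C[C@@H](O)[C@@H]12)c1ccccc1
F7 | step 13 | C5 ketone (C3=C4–C5=O enone) with 2β,7-dibenzoate and O1/O6 acetonide | O=C(OC[C@@]1(OC(C)(C)O2)[C@@H](OC(=O)c3ccccc3)C=CC(=O)[C@@H]12)c1ccccc1
F8 | step 13 | 5α-alcohol (cis to O6) with 2β,7-dibenzoate and O1/O6 acetonide | O=C(OC[C@@]1(OC(C)(C)O2)[C@@H](OC(=O)c3ccccc3)C=C[C@H](O)[C@@H]12)c1ccccc1
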